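How far has E burnt on to X in this flask, early and late?

| setting | Thursday's | Sunday's | flask |
|---|---|---|---|
| D | 0.050 M | 0.050 M | 0.050 M |
| Q | 1 equiv | 4 equiv | 2.00 equiv |
| L | 0.058 mol% | 0.058 mol% | 0.058 mol% |
| J | 2.4 mol% | 2.4 mol% | 2.4 mol% |
| remark | run made earlier | run made earlier |  |
| time |  |  | 15 h |

| run | time / h | X / % | E / % |
|---|---|---|---|
| Thursday's | 1.33 | 0.5 | 8.2 |
| Thursday's | 3.00 | 2.9 | 23.3 |
| Thursday's | 8.00 | 12.7 | 46.7 |
| Thursday's | 20.0 | 20.4 | 57.2 |
| Sunday's | 5.00 | 36.8 | 24.3 |
| Sunday's | 10.0 | 69.2 | 15.8 |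
| Sunday's | 15.0 | 85.8 | 8.6 |
| Sunday's | 20.0 | 93.6 | 3.8 |

(readings scatter by 0.3 percentage points)



- share of X in X plus E at 20 min
- share of X in X plus E at 15 h
- which of X and E there is more of at 15 h

In Thursday's run at 20.0 h, E plus twice X comes to 98.0% of the Q charged, so I read D → E → X, with one Q per step. Between 5.00 h and 10.0 h of Sunday's run, X gains 0.323 h⁻¹ of the mean E, at a mean Q of 0.137 M:

burn constant = 2.36 M⁻¹ h⁻¹

burn time at this flask's charged Q = 4.24 h

This burn time, the pseudo-first-order lifetime of E against loss to X at the charged Q, sets my ladder. Thursday's readings extrapolate to a start-up lag of 0.500 h. Inside the lag, I take E to grow roughly as time squared and X as its cube, so: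

X/E ≈ time / (3 × burn time)

Past the lag, I take E to grow about linearly and X about as time squared, so:

X/E ≈ (time − lag) / (2 × burn time)

With Sunday's constant, on Thursday's run at 3.00 h, the second rule gives 0.147 and the readings 0.124, so it runs high there.

In this flask, 20 min falls inside the lag, and the share of X comes to 2.55%. The burn time is longer than the lag, so E builds first. By the second rule, X draws level at 8.98 h, earlier than 15 h, so X leads, with a share of 63.1%. That late figure is rough: it holds Q at its charge.

The forecast says 3%, 62% and X, below mine late, reading the burn step as “so it is first order in Q”.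

The flask gives 2.72%, 61.3% and X, with X at 56.2% and E at 35.5%.

    D + L → L + G (k = 7000 M⁻¹ h⁻¹)
    Q + J + G → J + E (k = 12000 M⁻² h⁻¹)
    Q + E → X (k = 2.40 M⁻¹ h⁻¹)

X draws level at 9.34 h, after my 8.98 h, and the late share stands 1.8 percentage points below mine. The neighbour flask with 0.020 M of D, at the same equivalents, has a burn time of 10.6 h. Keeping Thursday's lag, level then comes at 21.7 h, later than 15 h, so I expect E ahead, with a share of X of 40.6%. At 15 h that neighbour holds E 31.7% against X 19.4%, a share of 38.0%.

Readings and results stem from a simulated flask from invented constants; scatter was added.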